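**Plan**
- The retrosynthesis first cuts the aryl–prenyl bond C3'–C1'' on ring B, then the two bonds of ring C that one oxidative rearrangement makes (C3–C1' and O1–C2), and last the enone C=C of a 2'-hydroxychalcone (crossed aldol).
- Forward: a ring B aldehyde and a ring A ketone are condensed to the chalcone; ring C then arises by a 1,2-aryl shift and pyranone closure in one flask; ring B is iodinated and prenylated at the end.
- Enabling feature: ring B bears oxygen on C2', C4' and C6', that is on both ortho carbons and the para carbon of the migrating carbon C1', so it bridges and shifts readily. Before prenylation C3' and C5' are equivalent, so mono-functionalisation of ring B has only one outcome.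
- The prenyl alkene is kept away from both the thallium oxidant and BCl3: the benzyl ethers are exchanged for acetates before the coupling, and the last step is a mild methanolysis.
- Stereochemistry: the target has no stereocenter and no stereogenic alkene; the E geometry of the chalcone and the racemic center of the acetal intermediate are erased when ring C forms.

Key step: step 5

Remark: the C3–C1' axis is taken as freely rotating, so no axial descriptor is assigned. The prenylstannane and the other small reagents are taken as purchased.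

**Step 1**
Reactants: 1 2,4,6-trihydroxybenzaldehyde; 2 dimethyl sulfate
Product: 3 2,6-dihydroxy-4-methoxybenzaldehyde
Conditions: Me2SO4 (1.0 equiv), K2CO3 (1.0 equiv), acetone, rt
Reagents that add atoms: dimethyl sulfate, COS(=O)(=O)OC
Why: Williamson etherification under stoichiometric control, in which the 4-hydroxyl (para to the formyl group and not chelated to it) is the most acidic and should be methylated first while both ortho hydroxyls stay hydrogen-bonded to the carbonyl.

**Step 2**
Reactants: 3 2,6-dihydroxy-4-methoxybenzaldehyde; 4 benzyl bromide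
Product: 5 2,6-bis(benzyloxy)-4-methoxybenzaldehyde
Conditions: BnBr (2.5 equiv), K2CO3 (3 equiv), DMF, 60 °C
Reagents that add atoms: benzyl bromide, BrCc1ccccc1
Why: Williamson etherification in a dipolar aprotic solvent with excess halide overcomes the hydrogen bond of the ortho hydroxyls, and the non-enolisable aldehyde tolerates K2CO3.

**Step 3**
Reactants: 6 2,4-dihydroxyacetophenone; 4 benzyl bromide
Product: 7 1-[4-(benzyloxy)-2-hydroxyphenyl]ethan-1-one
Conditions: BnBr (1.05 equiv), K2CO3 (1.1 equiv), acetone, reflux
Reagents that add atoms: benzyl bromide, BrCc1ccccc1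
Why: Regioselective Williamson etherification, since the 2-hydroxyl is held in a hydrogen bond to the ketone and only the 4-hydroxyl should react with one equivalent of halide.

**Step 4**
Reactants: 5 2,6-bis(benzyloxy)-4-methoxybenzaldehyde; 7 1-[4-(benzyloxy)-2-hydroxyphenyl]ethan-1-one
Product: 8 (E)-1-[4-(benzyloxy)-2-hydroxyphenyl]-3-[2,6-bis(benzyloxy)-4-methoxyphenyl]prop-2-en-1-one
Conditions: KOH (50% aq), EtOH/THF, rt; then cold dilute HCl to pH 5
Reagents that add atoms: none
Why: Claisen–Schmidt condensation, in which the ketone enolate adds to the non-enolisable aldehyde and E1cB loss of water gives the conjugated enone as its thermodynamic E isomer, the benzyl and methyl ethers being inert to KOH.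

**Step 5**
Reactants: 8 (E)-1-[4-(benzyloxy)-2-hydroxyphenyl]-3-[2,6-bis(benzyloxy)-4-methoxyphenyl]prop-2-en-1-one
Product: 10 7-(benzyloxy)-3-[2,6-bis(benzyloxy)-4-methoxyphenyl]-4H-chromen-4-one, via dimethyl acetal 9 (not isolated)
Conditions: Tl(NO3)3·3H2O (1.1 equiv), MeOH/CH(OMe)3/CH2Cl2, rt; then 10% aq HCl, 50 °C, same flask
Reagents that add atoms: none
Why: Trivalent thallium adds to the enone C=C with methanol entering at the benzylic carbon (oxythallation), and as monovalent thallium departs from the alpha carbon ring B shifts to it through a bridged phenonium ion, forming C3–C1', while methanol captures the remaining oxocarbenium ion as dimethyl acetal 9. This is the known oxidative rearrangement of 2'-hydroxychalcones to isoflavones, the laboratory counterpart of the biosynthetic aryl shift. On addition of HCl the acetal ionises, the ring A phenol closes ring C by 6-exo-trig attack on the oxocarbenium carbon (O1–C2), and loss of methanol gives the pyranone. No stereocenter is set, since the alpha center of 9 is racemic and becomes sp2 in 10. The step needs the aryl shift to outrun both direct closure of the phenol onto the thalliated alkene (aurone or flavone formation) and attack of the oxidant on the arenes. The three ether oxygens ortho and para to C1' make ring B an excellent bridging group, the phenol is chelated to the ketone, and only a slight excess of oxidant is used.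

**Step 6**
Reactants: 10 7-(benzyloxy)-3-[2,6-bis(benzyloxy)-4-methoxyphenyl]-4H-chromen-4-one; 11 N-iodosuccinimide
Product: 12 7-(benzyloxy)-3-[2,6-bis(benzyloxy)-3-iodo-4-methoxyphenyl]-4H-chromen-4-one
Conditions: NIS (1.0 equiv), TFA (cat.), MeCN/CH2Cl2, 0 °C to rt, dark
Reagents that add atoms: N-iodosuccinimide, O=C1CCC(=O)N1I
Why: Electrophilic aromatic iodination, in which ring B (three ether oxygens ortho or para to C3' and C5') is far more nucleophilic than the carbonyl-deactivated ring A, and the equivalence of the two open positions means one equivalent of NIS should give a single monoiodide.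

**Step 7**
Reactants: 12 7-(benzyloxy)-3-[2,6-bis(benzyloxy)-3-iodo-4-methoxyphenyl]-4H-chromen-4-one
Product: 13 3-(2,6-dihydroxy-3-iodo-4-methoxyphenyl)-7-hydroxy-4H-chromen-4-one
Conditions: BCl3 (1 M in CH2Cl2, 6 equiv), C6HMe5 (9 equiv), CH2Cl2, −78 °C; MeOH quench
Reagents that add atoms: none
Why: Lewis-acid ether cleavage, in which BCl3 removes aryl benzyl ethers at −78 °C and pentamethylbenzene traps the benzyl cations before they alkylate ring B, while the 4'-methyl ether (no neighbouring carbonyl to chelate boron) and the C–I bond should persist at this temperature.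

**Step 8**
Reactants: 13 3-(2,6-dihydroxy-3-iodo-4-methoxyphenyl)-7-hydroxy-4H-chromen-4-one; 14 acetic anhydride
Product: 15 3-(2,6-diacetoxy-3-iodo-4-methoxyphenyl)-4-oxo-4H-chromen-7-yl acetate
Conditions: Ac2O, pyridine, DMAP (cat.), CH2Cl2, 0 °C to rt
Reagents that add atoms: acetic anhydride, CC(=O)OC(C)=O
Why: DMAP-catalysed O-acylation of all three phenols installs base-labile groups that can later be removed without acid, which a prenyl group ortho to a free phenol would not tolerate (chroman formation).

**Step 9**
Reactants: 15 3-(2,6-diacetoxy-3-iodo-4-methoxyphenyl)-4-oxo-4H-chromen-7-yl acetate; 16 tributyl(3-methylbut-2-en-1-yl)stannane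
Product: 17 3-[2,6-diacetoxy-4-methoxy-3-(3-methylbut-2-en-1-yl)phenyl]-4-oxo-4H-chromen-7-yl acetate
Conditions: Pd(PPh3)4 (10 mol %), DMF, 90 °C, degassed
Reagents that add atoms: tributyl(3-methylbut-2-en-1-yl)stannane, CCCC[Sn](CCCC)(CCCC)CC=C(C)C
Why: Stille coupling, in which zerovalent palladium inserts into the C3'–I bond, the allylic stannane transfers the prenyl group and reductive elimination at the less substituted allyl terminus should give the linear 3-methylbut-2-enyl arene, the aryl acetates and the chromone being inert under these neutral conditions.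

**Step 10**
Reactants: 17 3-[2,6-diacetoxy-4-methoxy-3-(3-methylbut-2-en-1-yl)phenyl]-4-oxo-4H-chromen-7-yl acetate
Product: 18 3-[2,6-dihydroxy-4-methoxy-3-(3-methylbut-2-en-1-yl)phenyl]-7-hydroxy-4H-chromen-4-one
Conditions: K2CO3 (0.3 equiv), MeOH, 0 °C to rt; aq NH4Cl
Reagents that add atoms: none
Why: Base-catalysed transesterification (Zemplén-type methanolysis) of the three aryl acetates is fast at or below room temperature and should leave the prenyl alkene, the methyl ether and the pyranone untouched.

**Compound list**
1 | 2,4,6-trihydroxybenzaldehyde | O=Cc1c(O)cc(O)cc1O | starting material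
2 | dimethyl sulfate | COS(=O)(=O)OC | starting material
3 | 2,6-dihydroxy-4-methoxybenzaldehyde | COc1cc(O)c(C=O)c(O)c1 | intermediate
4 | benzyl bromide | BrCc1ccccc1 | starting material
5 | 2,6-bis(benzyloxy)-4-methoxybenzaldehyde | COc1cc(OCc2ccccc2)c(C=O)c(OCc2ccccc2)c1 | intermediate
6 | 2,4-dihydroxyacetophenone | CC(=O)c1ccc(O)cc1O | starting material
7 | 1-[4-(benzyloxy)-2-hydroxyphenyl]ethan-1-one | CC(=O)c1ccc(OCc2ccccc2)cc1O | intermediate
8 | (E)-1-[4-(benzyloxy)-2-hydroxyphenyl]-3-[2,6-bis(benzyloxy)-4-methoxyphenyl]prop-2-en-1-one | COc1cc(OCc2ccccc2)c(/C=C/C(=O)c2ccc(OCc3ccccc3)cc2O)c(OCc2ccccc2)c1 | intermediate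
9 | 1-[4-(benzyloxy)-2-hydroxyphenyl]-2-[2,6-bis(benzyloxy)-4-methoxyphenyl]-3,3-dimethoxypropan-1-one (racemic, not isolated) | COc1cc(OCc2ccccc2)c(C(C(OC)OC)C(=O)c2ccc(OCc3ccccc3)cc2O)c(OCc2ccccc2)c1 | intermediate
10 | 7-(benzyloxy)-3-[2,6-bis(benzyloxy)-4-methoxyphenyl]-4H-chromen-4-one | COc1cc(OCc2ccccc2)c(-c2coc3cc(OCc4ccccc4)ccc3c2=O)c(OCc2ccccc2)c1 | intermediate
11 | N-iodosuccinimide | O=C1CCC(=O)N1I | starting material
12 | 7-(benzyloxy)-3-[2,6-bis(benzyloxy)-3-iodo-4-methoxyphenyl]-4H-chromen-4-one | COc1cc(OCc2ccccc2)c(-c2coc3cc(OCc4ccccc4)ccc3c2=O)c(OCc2ccccc2)c1I | intermediate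
13 | 3-(2,6-dihydroxy-3-iodo-4-methoxyphenyl)-7-hydroxy-4H-chromen-4-one | COc1cc(O)c(-c2coc3cc(O)ccc3c2=O)c(O)c1I | intermediate
14 | acetic anhydride | CC(=O)OC(C)=O | starting material
15 | 3-(2,6-diacetoxy-3-iodo-4-methoxyphenyl)-4-oxo-4H-chromen-7-yl acetate | COc1cc(OC(C)=O)c(-c2coc3cc(OC(C)=O)ccc3c2=O)c(OC(C)=O)c1I | intermediate
16 | tributyl(3-methylbut-2-en-1-yl)stannane | CCCC[Sn](CCCC)(CCCC)CC=C(C)C | starting material
17 | 3-[2,6-diacetoxy-4-methoxy-3-(3-methylbut-2-en-1-yl)phenyl]-4-oxo-4H-chromen-7-yl acetate | COc1cc(OC(C)=O)c(-c2coc3cc(OC(C)=O)ccc3c2=O)c(OC(C)=O)c1CC=C(C)C | intermediate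
18 | 3-[2,6-dihydroxy-4-methoxy-3-(3-methylbut-2-en-1-yl)phenyl]-7-hydroxy-4H-chromen-4-one | COc1cc(O)c(-c2coc3cc(O)ccc3c2=O)c(O)c1CC=C(C)C | target

**Count and risks**
Total step count: 10. Longest linear sequence: 9 steps (steps 1, 2 and 4 to 10; step 3 is the side branch).

Steps most likely to fail:

1. Step 5. Trivalent thallium may oxidise or thallate the very electron-rich ring B at its open positions, or the phenol may close onto the thalliated alkene before the aryl shift takes place. The fallback sets out from 8 and comes back at 10, and it uses a non-oxidative rearrangement. The chelated phenol of 8 would be capped (MOMCl, NaH, DMF, 0 °C) to give (E)-1-[4-(benzyloxy)-2-(methoxymethoxy)phenyl]-3-[2,6-bis(benzyloxy)-4-methoxyphenyl]prop-2-en-1-one F1. Weitz–Scheffer epoxidation (H2O2, NaOH, MeOH/THF) should then give racemic trans-[4-(benzyloxy)-2-(methoxymethoxy)phenyl]{3-[2,6-bis(benzyloxy)-4-methoxyphenyl]oxiran-2-yl}methanone F2. BF3·OEt2 in CH2Cl2 at low temperature should open the epoxide at the benzylic carbon, which the trialkoxyphenyl ring stabilises, and a 1,2-shift of the aroyl group should give racemic 3-[4-(benzyloxy)-2-(methoxymethoxy)phenyl]-2-[2,6-bis(benzyloxy)-4-methoxyphenyl]-3-oxopropanal F3. Methanolic HCl would then remove the methoxymethyl group, and the freed phenol should condense with the aldehyde to give 10.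

2. Step 9. Oxidative addition and transmetalation at a carbon flanked by two ortho substituents may be slow, and allylic transposition during transfer of the prenyl group would deliver the branched 1,1-dimethylallyl isomer. The fallback sets out from 15 and comes back at 17, and it builds the side chain in two stages. Stille coupling with the small, symmetric allyl group (allyltributylstannane, Pd(PPh3)4, DMF, 80 °C) should give 3-[2,6-diacetoxy-4-methoxy-3-(prop-2-en-1-yl)phenyl]-4-oxo-4H-chromen-7-yl acetate F4. Olefin cross-metathesis with excess 2-methylbut-2-ene (second-generation Grubbs catalyst, CH2Cl2, 40 °C) should then turn the terminal alkene into the trisubstituted one of 17.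

3. Step 1. Alkylation may run on to a second hydroxyl, or occur at carbon of the phloroglucinol nucleus, instead of stopping at the 4-oxygen. The fallback sets out from 1 and comes back at 3, and it replaces selective alkylation by selective cleavage. Exhaustive methylation (Me2SO4 in excess, K2CO3, acetone, reflux) should give 2,4,6-trimethoxybenzaldehyde F5. Excess AlCl3 in CH2Cl2 at reflux should then remove only the two methyl groups ortho to the formyl group, through chelation of aluminium between the carbonyl and each neighbouring ether oxygen, leaving the para methyl ether of 3.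

Further compounds
F1 | step 5 | (E)-1-[4-(benzyloxy)-2-(methoxymethoxy)phenyl]-3-[2,6-bis(benzyloxy)-4-methoxyphenyl]prop-2-en-1-one | COCOc1cc(OCc2ccccc2)ccc1C(=O)/C=C/c1c(OCc2ccccc2)cc(OC)cc1OCc1ccccc1
F2 | step 5 | trans-[4-(benzyloxy)-2-(methoxymethoxy)phenyl]{3-[2,6-bis(benzyloxy)-4-methoxyphenyl]oxiran-2-yl}methanone (racemic, one enantiomer drawn) | COCOc1cc(OCc2ccccc2)ccc1C(=O)[C@H]1O[C@@H]1c1c(OCc2ccccc2)cc(OC)cc1OCc1ccccc1
F3 | step 5 | 3-[4-(benzyloxy)-2-(methoxymethoxy)phenyl]-2-[2,6-bis(benzyloxy)-4-methoxyphenyl]-3-oxopropanal (racemic) | COCOc1cc(OCc2ccccc2)ccc1C(=O)C(C=O)c1c(OCc2ccccc2)cc(OC)cc1OCc1ccccc1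
F4 | step 9 | 3-[2,6-diacetoxy-4-methoxy-3-(prop-2-en-1-yl)phenyl]-4-oxo-4H-chromen-7-yl acetate | COc1cc(OC(C)=O)c(-c2coc3cc(OC(C)=O)ccc3c2=O)c(OC(C)=O)c1CC=C
F5 | step 1 | 2,4,6-trimethoxybenzaldehyde | COc1cc(OC)c(C=O)c(OC)c1
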